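Readings and results stem from a simulated flask from invented constants, and the scatter is random.

Read the two earlier runs as a ladder of times, the fast rung first.

| setting | epsilon | zeta | flask |
|---|---|---|---|
| starting complex | 1 M | 0.50 M | 1.0 M |
| incoming ligand | 1.2 equiv | 2.5 equiv | 2.50 equiv |
| remark | run made earlier | run made earlier |  |
| time |  |  | 50 min |

- epsilon (time / min: complex with two exchanged / %): 0.667: 4.5; 2.50: 16.4; 8.00: 14.5; 30.0: 8.4
- zeta (time / min: complex with two exchanged / %): 0.667: 7.4; 2.50: 27.0; 8.00: 32.8; 30.0: 15.5

(each reading ± 0.5 percentage points)

- the best time, 50 min at the latest, for complex with two exchanged
- the amount of complex with two exchanged, in percent of the starting complex charged, at that time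
- earliest time at which at least nineteen twentieths of that best amount are there, in min
- latest time at which they still are, in min

- the earlier runs were read with a standard deviation of 0.5 percentage points

On the fast rung, complex with two exchanged climbs. In the zeta run, the slope of the first reading reaches the highest reading in 2.96 min. On the slow rung it leaks away, halving between the last two zeta readings in 20.3 min. That is longer than the climb, so the highest reading stands near what the climb reached.

Now compare heights, so that time drops out. Epsilon and zeta charge nearly the same c(incoming ligand), 1.20 M and 1.25 M, at different c(starting complex), yet their highest readings are 0.164 M and 0.164 M. Their mean ratio, 13.4%, is the peak share: highest c(complex with two exchanged) over charged c(incoming ligand).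

These two runs leave it untested whether the peak share holds at another c(incoming ligand), theirs being nearly the same, so taking it as constant is my assumption. On that assumption, my own reckoning for the flask is 33.5% of the starting complex. Its c(incoming ligand), 2.50 M, is twice zeta's, so if the climb speeds up in step, zeta's top, which lies between the readings either side of its highest, moves to between 1.25 min and 15.0 min.

The forecast, which calls itself “a tentative empirical extrapolation”, puts the best at 36% after 3.5 min, more than my figure, with the window from 2.6 min to 5.5 min.

The flask gives 34.3% at 2.89 min, with the window from 1.91 min to 4.47 min, which is a peak share of 13.7% against my 13.4%.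

    starting complex + incoming ligand → leaving ligand + complex with one exchanged (k = 0.00480 M⁻¹ s⁻¹)
    complex with one exchanged + incoming ligand → leaving ligand + complex with two exchanged (k = 0.0220 M⁻¹ s⁻¹)
    complex with two exchanged + incoming ligand → leaving ligand + complex with three exchanged (k = 0.00180 M⁻¹ s⁻¹)
    crystals ⇌ leaving ligand, rate k4*(cs4 - [leaving ligand]) while solid is left; crystals form when [leaving ligand] > cs4 (solubility = 0.480 M, k = 0.100 s⁻¹)
    incoming ligand → decomposition product (k = 1.20 × 10⁻⁵ s⁻¹)
    starting complex + complex with two exchanged → side product (k = 0.0110 M⁻¹ s⁻¹)

In the flask, the half-life of complex with two exchanged by its step with starting complex, other concentrations as charged, is 1.1 min, close to the 0.96 min of starting complex by its first step. At the best time in the flask, side product, each unit counted as two of the starting complex, holds 32.8% against 34.3% of complex with two exchanged, with 16.4% of starting complex, the limiting reagent, still there. With 1.50 equiv of incoming ligand, the neighbouring flask's best is 22.9%, where the peak share gives 20.1%.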